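**Retrosynthetic overview**

1. The target is two (2R,3S)-2,3-trans-3',4',7,8-tetrahydroxyflavan-3-ol halves joined from C5 of one half to C6 of the other. The last operations are hydrogenolysis of eight benzyl ethers and a two-fold Baeyer–Villiger oxidation that turns two C3-acetyl groups (temporary activating groups) into the C3–O bonds with retention.
2. Key disconnection: the C2–C3 bond of ring C in the 5-linked half, cut together with its twin in the 6-linked half. Both rings C close in one operation from an achiral bis-enone, by 1,5-hydride transfer from C2 to C4 followed by C3-to-C2 bond formation under a chiral primary amine salt.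
3. Enabling feature: in each half the C2–H bond is benzylic to the catechol ring B (para oxygen at C4') and alpha to the ring oxygen O1, hence hydridic. It lies 1,5 to C4 (H–C2–O1–C8a–C4a–C4), which the target keeps as an unoxygenated CH2, and the O1=C2 oxocarbenium ion left behind is trapped by C3.
4. The bis-enone comes from a biaryl bis-salicylaldehyde by O-alkylation with the ring B benzyl chloride and Wittig olefination. The bis-salicylaldehyde comes from Suzuki–Miyaura coupling of two pyrogallol-type arenes, Vilsmeier–Haack formylation and chelation-controlled ortho-debenzylation.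
5. Ring order: rings A and B are bought as arenes, the A–A biaryl bond is made in step 5, and the two rings C close last (step 10), which sets all four stereocentres.

Key step: step 10

Assumption: the biaryl axis carries only two ortho substituents and is treated as freely rotating, in line with the target structure, which defines no axial configuration.

**Route**

Step 1
Reactants: 1 2,3,4-trihydroxybenzaldehyde; 2 benzyl bromide
Product: 3 2,3,4-tris(benzyloxy)benzaldehyde
Conditions: BnBr (3.6 equiv), K2CO3, DMF, 60 °C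
Reagents that add atoms: benzyl bromide BrCc1ccccc1
Why: Williamson etherification of all three phenols; the formyl-chelated 2-OH reacts last and is driven to completion by excess bromide and heat.

Step 2
Reactants: 3 2,3,4-tris(benzyloxy)benzaldehyde; 4 N-bromosuccinimide
Product: 5 5-bromo-2,3,4-tris(benzyloxy)benzaldehyde
Conditions: NBS, MeCN, rt, dark
Reagents that add atoms: N-bromosuccinimide O=C1CCC(=O)N1Br
Why: Electrophilic aromatic bromination should go to C5, the only free position that is ortho to one benzyloxy group and para to another, whereas C6 sits next to the deactivating formyl group.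

Step 3
Reactants: 6 5-bromobenzene-1,2,3-triol; 2 benzyl bromide
Product: 7 5-bromo-1,2,3-tris(benzyloxy)benzene
Conditions: BnBr (3.6 equiv), K2CO3, DMF, 60 °C, under N2
Reagents that add atoms: benzyl bromide BrCc1ccccc1
Why: Williamson etherification protects the three phenols as benzyl ethers.

Step 4
Reactants: 7 5-bromo-1,2,3-tris(benzyloxy)benzene; 8 bis(pinacolato)diboron
Product: 9 2-[3,4,5-tris(benzyloxy)phenyl]-4,4,5,5-tetramethyl-1,3,2-dioxaborolane
Conditions: B2pin2, Pd(dppf)Cl2 (3 mol %), KOAc, 1,4-dioxane, 90 °C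
Reagents that add atoms: bis(pinacolato)diboron CC1(C)OB(OC1(C)C)B1OC(C)(C)C(C)(C)O1
Why: Miyaura borylation of the aryl bromide.

Step 5
Reactants: 5 5-bromo-2,3,4-tris(benzyloxy)benzaldehyde; 9 2-[3,4,5-tris(benzyloxy)phenyl]-4,4,5,5-tetramethyl-1,3,2-dioxaborolane
Product: 10 2,3,4-tris(benzyloxy)-5-[3,4,5-tris(benzyloxy)phenyl]benzaldehyde
Conditions: Pd(PPh3)4 (5 mol %), K2CO3, 1,4-dioxane/H2O, 90 °C
Reagents that add atoms: none
Why: Suzuki–Miyaura coupling joins the two rings A at the carbons that become C6 of one half and C5 of the other.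

Step 6
Reactants: 10 2,3,4-tris(benzyloxy)-5-[3,4,5-tris(benzyloxy)phenyl]benzaldehyde; 11 N,N-dimethylformamide; 12 water
Product: 14 2,3,4-tris(benzyloxy)-6-[2,3,4-tris(benzyloxy)-5-formylphenyl]benzaldehyde, via aryl iminium chloride 13 (not isolated)
Conditions: POCl3, DMF, 0 to 70 °C; then H2O
Reagents that add atoms: N,N-dimethylformamide CN(C)C=O (formyl carbon); water O (formyl oxygen)
Why: Vilsmeier–Haack formylation: the tris(benzyloxy)phenyl ring is the only activated ring, its two free positions are equivalent (ortho to one outer benzyloxy group, para to the other), and the other ring is deactivated by its formyl group; the iminium salt is hydrolysed on work-up.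

Step 7
Reactants: 14 2,3,4-tris(benzyloxy)-6-[2,3,4-tris(benzyloxy)-5-formylphenyl]benzaldehyde
Product: 15 3,4-bis(benzyloxy)-6-[2,3-bis(benzyloxy)-5-formyl-4-hydroxyphenyl]-2-hydroxybenzaldehyde
Conditions: MgBr2·OEt2 (3 equiv), toluene/Et2O, 80 °C; then 1 M HCl
Reagents that add atoms: none
Why: Chelation-controlled dealkylation: magnesium held between a formyl oxygen and the adjacent ether oxygen activates only that benzyl group for attack by bromide, one on each ring.

Step 8
Reactants: 15 3,4-bis(benzyloxy)-6-[2,3-bis(benzyloxy)-5-formyl-4-hydroxyphenyl]-2-hydroxybenzaldehyde; 16 3,4-bis(benzyloxy)benzyl chloride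
Product: 17 3,4-bis(benzyloxy)-2-{[3,4-bis(benzyloxy)phenyl]methoxy}-6-[2,3-bis(benzyloxy)-4-{[3,4-bis(benzyloxy)phenyl]methoxy}-5-formylphenyl]benzaldehyde
Conditions: K2CO3, KI (cat.), DMF, 60 °C
Reagents that add atoms: 3,4-bis(benzyloxy)benzyl chloride ClCc1ccc(OCc2ccccc2)c(OCc2ccccc2)c1
Why: Williamson etherification of the two chelated phenols with the benzylic chloride that brings in ring B and the future C2 of each half.

Step 9
Reactants: 17 bis-aldehyde from step 8; 18 1-(triphenyl-λ5-phosphanylidene)propan-2-one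
Product: 19 (E)-4-{3,4-bis(benzyloxy)-2-{[3,4-bis(benzyloxy)phenyl]methoxy}-6-[2,3-bis(benzyloxy)-4-{[3,4-bis(benzyloxy)phenyl]methoxy}-5-[(E)-3-oxobut-1-enyl]phenyl]phenyl}but-3-en-2-one (bis-enone)
Conditions: toluene, 110 °C
Reagents that add atoms: 1-(triphenyl-λ5-phosphanylidene)propan-2-one CC(=O)C=P(c1ccccc1)(c1ccccc1)c1ccccc1
Why: Wittig olefination with a stabilised ylide should give the E-enones and tolerate the flanking ortho substituents.

Step 10
Reactants: 19 bis-enone
Product: 20 5,6'-linked bis[(2S,3S)-3-acetyl-7,8-bis(benzyloxy)-2-(3,4-bis(benzyloxy)phenyl)chromane] (2,3-trans in both halves; C5 of one chromane bonded to C6 of the other)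
Conditions: 9-amino-9-deoxy-epi-quinidine or 9-amino-9-deoxy-epi-quinine (40 mol %, pseudoenantiomer giving 2S,3S), CF3CO2H (80 mol %), toluene, 60 °C
Reagents that add atoms: none
Why: Proposed new method: the primary amine salt converts each enone into an iminium ion whose C4 takes the hydride from C2 of the facing ring B benzyl ether through a six-membered (1,5) transition state, and the enamine so formed (nucleophilic C3) then bonds to C2 of the O1=C2 oxocarbenium ion, which ring B stabilises through its para oxygen, before hydrolysis frees the ketone and the catalyst. The closest known reaction type is the acid-catalysed 1,5-hydride shift/cyclisation (internal redox) of aryl benzyl ethers carrying an ortho alkylidene acceptor, which gives 2-arylchromans, together with its enantioselective iminium-catalysed form on enals with ether or amine hydride donors; the pairing of an enone, a chiral primary amine and an aryl benzyl ether donor, run on two arms at once, has not been shown. Each ring C closes in the 6-(enolexo)-endo-trig mode, the enamine carbon C3 attacking the oxocarbenium carbon C2. C2 is set in the bond-forming event by the face of the oxocarbenium ion that the chiral enamine reaches, each arm being steered by its own catalyst molecule, and C3, which stays epimerisable through the enamine, should settle trans to the C2 aryl group with both substituents equatorial. Of the ten ArO–CH2 groups only the two O1–CH2 groups lie 1,5 to an acceptor carbon, which secures the site selectivity, and C4 ends as a CH2 group without a stereocentre. The absolute sense is the open point: whichever pseudoenantiomer of the amine delivers the (2S,3S) ketone in a first run is taken.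

Step 11
Reactants: 20 bis-ketone; 21 3-chloroperoxybenzoic acid
Product: 22 (2R,2'R,3S,3'S)-7,7',8,8'-tetrakis(benzyloxy)-2,2'-bis[3,4-bis(benzyloxy)phenyl]-3,3',4,4'-tetrahydro-2H,2'H-[5,6'-bichromene]-3,3'-diyl diacetate
Conditions: mCPBA (6 equiv), CH2Cl2, 0 °C to rt, dark
Reagents that add atoms: 3-chloroperoxybenzoic acid OOC(=O)c1cccc(Cl)c1
Why: Baeyer–Villiger oxidation: the secondary carbon C3 migrates in preference to methyl with retention, so each trans acetyl group becomes the trans acetate (the C2 descriptor changes from S to R only through the priority change at C3).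

Step 12
Reactants: 22 bis-acetate
Product: 23 (2R,2'R,3S,3'S)-7,7',8,8'-tetrakis(benzyloxy)-2,2'-bis[3,4-bis(benzyloxy)phenyl]-3,3',4,4'-tetrahydro-2H,2'H-[5,6'-bichromene]-3,3'-diol
Conditions: K2CO3 (cat.), MeOH/THF, rt
Reagents that add atoms: none
Why: Base-catalysed transesterification of the two secondary acetates; no centre is epimerisable under these conditions.

Step 13
Reactants: 23 octabenzyl diol
Product: 24 (2R,2'R,3S,3'S)-2,2'-bis(3,4-dihydroxyphenyl)-3,3',4,4'-tetrahydro-2H,2'H-[5,6'-bichromene]-3,3',7,7',8,8'-hexol (target)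
Conditions: H2 (1 atm), Pd(OH)2/C, THF/MeOH, rt, work-up under argon
Reagents that add atoms: none
Why: Hydrogenolysis of the eight aryl benzyl ethers; the benzylic C2–O1 bond of ring C is expected to survive these neutral conditions, as it does in benzylated flavan-3-ols, and no stereocentre is touched.

**Compound list**

1 | 2,3,4-trihydroxybenzaldehyde | O=Cc1ccc(O)c(O)c1O | starting material
2 | benzyl bromide | BrCc1ccccc1 | starting material
3 | 2,3,4-tris(benzyloxy)benzaldehyde | O=Cc1ccc(OCc2ccccc2)c(OCc2ccccc2)c1OCc1ccccc1 | intermediate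
4 | N-bromosuccinimide | O=C1CCC(=O)N1Br | starting material
5 | 5-bromo-2,3,4-tris(benzyloxy)benzaldehyde | O=Cc1cc(Br)c(OCc2ccccc2)c(OCc2ccccc2)c1OCc1ccccc1 | intermediate
6 | 5-bromobenzene-1,2,3-triol | Oc1cc(Br)cc(O)c1O | starting material
7 | 5-bromo-1,2,3-tris(benzyloxy)benzene | Brc1cc(OCc2ccccc2)c(OCc2ccccc2)c(OCc2ccccc2)c1 | intermediate
8 | bis(pinacolato)diboron | CC1(C)OB(OC1(C)C)B1OC(C)(C)C(C)(C)O1 | starting material
9 | 2-[3,4,5-tris(benzyloxy)phenyl]-4,4,5,5-tetramethyl-1,3,2-dioxaborolane | CC1(C)OB(OC1(C)C)c1cc(OCc2ccccc2)c(OCc2ccccc2)c(OCc2ccccc2)c1 | intermediate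
10 | 2,3,4-tris(benzyloxy)-5-[3,4,5-tris(benzyloxy)phenyl]benzaldehyde | O=Cc1cc(-c2cc(OCc3ccccc3)c(OCc3ccccc3)c(OCc3ccccc3)c2)c(OCc2ccccc2)c(OCc2ccccc2)c1OCc1ccccc1 | intermediate
11 | N,N-dimethylformamide | CN(C)C=O | starting material
12 | water | O | starting material
13 | N-{[2,3,4-tris(benzyloxy)-6-(2,3,4-tris(benzyloxy)-5-formylphenyl)phenyl]methylidene}-N-methylmethanaminium chloride | C[N+](C)=Cc1c(-c2cc(C=O)c(OCc3ccccc3)c(OCc3ccccc3)c2OCc2ccccc2)cc(OCc2ccccc2)c(OCc2ccccc2)c1OCc1ccccc1.[Cl-] | intermediate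
14 | 2,3,4-tris(benzyloxy)-6-[2,3,4-tris(benzyloxy)-5-formylphenyl]benzaldehyde | O=Cc1cc(-c2cc(OCc3ccccc3)c(OCc3ccccc3)c(OCc3ccccc3)c2C=O)c(OCc2ccccc2)c(OCc2ccccc2)c1OCc1ccccc1 | intermediate
15 | 3,4-bis(benzyloxy)-6-[2,3-bis(benzyloxy)-5-formyl-4-hydroxyphenyl]-2-hydroxybenzaldehyde | O=Cc1cc(-c2cc(OCc3ccccc3)c(OCc3ccccc3)c(O)c2C=O)c(OCc2ccccc2)c(OCc2ccccc2)c1O | intermediate
16 | 3,4-bis(benzyloxy)benzyl chloride | ClCc1ccc(OCc2ccccc2)c(OCc2ccccc2)c1 | starting material
17 | 3,4-bis(benzyloxy)-2-{[3,4-bis(benzyloxy)phenyl]methoxy}-6-[2,3-bis(benzyloxy)-4-{[3,4-bis(benzyloxy)phenyl]methoxy}-5-formylphenyl]benzaldehyde | O=Cc1cc(-c2cc(OCc3ccccc3)c(OCc3ccccc3)c(OCc3ccc(OCc4ccccc4)c(OCc4ccccc4)c3)c2C=O)c(OCc2ccccc2)c(OCc2ccccc2)c1OCc1ccc(OCc2ccccc2)c(OCc2ccccc2)c1 | intermediate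
18 | 1-(triphenyl-λ5-phosphanylidene)propan-2-one | CC(=O)C=P(c1ccccc1)(c1ccccc1)c1ccccc1 | starting material
19 | bis-enone: 17 with each formyl group replaced by an (E)-3-oxobut-1-enyl group | CC(=O)/C=C/c1cc(-c2cc(OCc3ccccc3)c(OCc3ccccc3)c(OCc3ccc(OCc4ccccc4)c(OCc4ccccc4)c3)c2/C=C/C(C)=O)c(OCc2ccccc2)c(OCc2ccccc2)c1OCc1ccc(OCc2ccccc2)c(OCc2ccccc2)c1 | intermediate
20 | 1,1'-[(2S,2'S,3S,3'S)-7,7',8,8'-tetrakis(benzyloxy)-2,2'-bis[3,4-bis(benzyloxy)phenyl]-3,3',4,4'-tetrahydro-2H,2'H-[5,6'-bichromene]-3,3'-diyl]di(ethan-1-one) | c1ccccc1COc1ccc([C@H]2Oc3c(cc(-c4cc(OCc5ccccc5)c(OCc5ccccc5)c5c4C[C@H](C(C)=O)[C@@H](c4ccc(OCc6ccccc6)c(OCc6ccccc6)c4)O5)c(OCc4ccccc4)c3OCc3ccccc3)C[C@@H]2C(C)=O)cc1OCc1ccccc1 | intermediate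
21 | 3-chloroperoxybenzoic acid | OOC(=O)c1cccc(Cl)c1 | starting material
22 | (2R,2'R,3S,3'S)-7,7',8,8'-tetrakis(benzyloxy)-2,2'-bis[3,4-bis(benzyloxy)phenyl]-3,3',4,4'-tetrahydro-2H,2'H-[5,6'-bichromene]-3,3'-diyl diacetate | c1ccccc1COc1ccc([C@H]2Oc3c(cc(-c4cc(OCc5ccccc5)c(OCc5ccccc5)c5c4C[C@H](OC(C)=O)[C@@H](c4ccc(OCc6ccccc6)c(OCc6ccccc6)c4)O5)c(OCc4ccccc4)c3OCc3ccccc3)C[C@@H]2OC(C)=O)cc1OCc1ccccc1 | intermediate
23 | (2R,2'R,3S,3'S)-7,7',8,8'-tetrakis(benzyloxy)-2,2'-bis[3,4-bis(benzyloxy)phenyl]-3,3',4,4'-tetrahydro-2H,2'H-[5,6'-bichromene]-3,3'-diol | c1ccccc1COc1ccc([C@H]2Oc3c(cc(-c4cc(OCc5ccccc5)c(OCc5ccccc5)c5c4C[C@H](O)[C@@H](c4ccc(OCc6ccccc6)c(OCc6ccccc6)c4)O5)c(OCc4ccccc4)c3OCc3ccccc3)C[C@@H]2O)cc1OCc1ccccc1 | intermediate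
24 | (2R,2'R,3S,3'S)-2,2'-bis(3,4-dihydroxyphenyl)-3,3',4,4'-tetrahydro-2H,2'H-[5,6'-bichromene]-3,3',7,7',8,8'-hexol | Oc1ccc([C@H]2Oc3c(cc(-c4cc(O)c(O)c5c4C[C@H](O)[C@@H](c4ccc(O)c(O)c4)O5)c(O)c3O)C[C@@H]2O)cc1O | target

**Count and risks**

Total step count: 13. Longest linear sequence: 11 steps (steps 1, 2, 5–13, or equally 3, 4, 5–13).

Steps most likely to fail:

1. Step 10 (labelled step). Hydride transfer to the donor-substituted iminium ion may be too slow. The facial selectivity at C2 may be low. The C2 configuration may also erode by reversible opening of ring C (beta-elimination of the phenoxide through the enamine), and the oxocarbenium ion may be hydrolysed with loss of ring B. The fallback uses known chemistry, still closes both rings C at C2–C3, sets out from 15 and returns at 23.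
   - The two phenols of 15 are converted with di-tert-butyl dicarbonate (DMAP cat., i-Pr2NEt, CH2Cl2) into the bis(aryl tert-butyl carbonate) dialdehyde F1.
   - BH3·SMe2 reduces both formyl groups to give the bis(benzylic alcohol) bis-carbonate F2.
   - Vinylmagnesium bromide (excess, THF, −78 °C to rt) deprotonates each alcohol; the carbonate migrates to the benzylic oxygen and is expelled to give an ortho-quinone methide, to which a second equivalent adds, giving the bis(2-allylphenol) F3.
   - Esterification with 3,4-bis(benzyloxy)benzoic acid (DCC, DMAP) gives the bis(aryl ester) F4.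
   - Petasis methylenation (Cp2TiMe2, toluene, 70 °C) gives the bis(1-arylvinyl aryl ether) F5.
   - Ring-closing metathesis (second-generation Grubbs catalyst, toluene, 80 °C) forms both C2=C3 bonds and gives the bis(2-aryl-4H-chromene) F6.
   - Asymmetric hydroboration with monoisopinocampheylborane (the antipode that delivers boron to the C3 face leading to 3S), then NaOH/H2O2, should give 23; syn addition of H to C2 and B to C3 makes each half 2,3-trans.

2. Step 7. More than the two chelated benzyl groups may be lost, or cleavage may stay incomplete at the more hindered formyl group. The fallback sets out from 14 and returns at 15. All six benzyl ethers are removed (BCl3, pentamethylbenzene, CH2Cl2, −78 °C) to give the hexahydroxy dialdehyde 2,3,4-trihydroxy-6-(5-formyl-2,3,4-trihydroxyphenyl)benzaldehyde F7. Its four non-chelated, more acidic hydroxyl groups (meta and para to the formyl groups) are then benzylated again (BnBr 4 equiv, NaHCO3, DMF, 40 °C), which leaves the two formyl-chelated ortho hydroxyl groups free and gives 15.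

3. Step 6. Electrophilic attack at a position flanked by the aryl group and a benzyloxy group may be slow, with acid-induced loss of benzyl groups on prolonged heating. The fallback sets out from 7 and 5 and returns at 14, with the formyl group installed before the coupling and the coupling polarity reversed. Vilsmeier–Haack formylation of 7 at the unhindered position between bromine and a benzyloxy group gives 6-bromo-2,3,4-tris(benzyloxy)benzaldehyde F8. Miyaura borylation of 5 (B2pin2, Pd(dppf)Cl2, KOAc) gives 2,3,4-tris(benzyloxy)-5-(4,4,5,5-tetramethyl-1,3,2-dioxaborolan-2-yl)benzaldehyde F9. Suzuki–Miyaura coupling of F8 with F9 (Pd(PPh3)4, K2CO3, dioxane/H2O) gives 14 directly.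

**Further compounds**

F1 | step 10 | bis(tert-butyl carbonate) of 15 | O=Cc1cc(-c2cc(OCc3ccccc3)c(OCc3ccccc3)c(OC(=O)OC(C)(C)C)c2C=O)c(OCc2ccccc2)c(OCc2ccccc2)c1OC(=O)OC(C)(C)C
F2 | step 10 | bis(hydroxymethyl) analogue of F1 | OCc1cc(-c2cc(OCc3ccccc3)c(OCc3ccccc3)c(OC(=O)OC(C)(C)C)c2CO)c(OCc2ccccc2)c(OCc2ccccc2)c1OC(=O)OC(C)(C)C
F3 | step 10 | bis(2-allylphenol): 15 with each formyl group replaced by an allyl group | C=CCc1cc(-c2cc(OCc3ccccc3)c(OCc3ccccc3)c(O)c2CC=C)c(OCc2ccccc2)c(OCc2ccccc2)c1O
F4 | step 10 | bis[3,4-bis(benzyloxy)benzoate] of F3 | C=CCc1cc(-c2cc(OCc3ccccc3)c(OCc3ccccc3)c(OC(=O)c3ccc(OCc4ccccc4)c(OCc4ccccc4)c3)c2CC=C)c(OCc2ccccc2)c(OCc2ccccc2)c1OC(=O)c1ccc(OCc2ccccc2)c(OCc2ccccc2)c1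
F5 | step 10 | bis{1-[3,4-bis(benzyloxy)phenyl]vinyl} ether of F3 | C=CCc1cc(-c2cc(OCc3ccccc3)c(OCc3ccccc3)c(OC(=C)c3ccc(OCc4ccccc4)c(OCc4ccccc4)c3)c2CC=C)c(OCc2ccccc2)c(OCc2ccccc2)c1OC(=C)c1ccc(OCc2ccccc2)c(OCc2ccccc2)c1
F6 | step 10 | 5,6'-linked bis[7,8-bis(benzyloxy)-2-(3,4-bis(benzyloxy)phenyl)-4H-chromene] | c1ccccc1COc1ccc(C2=CCc3cc(-c4cc(OCc5ccccc5)c(OCc5ccccc5)c5OC(c6ccc(OCc7ccccc7)c(OCc7ccccc7)c6)=CCc45)c(OCc4ccccc4)c(OCc4ccccc4)c3O2)cc1OCc1ccccc1
F7 | step 7 | 2,3,4-trihydroxy-6-(5-formyl-2,3,4-trihydroxyphenyl)benzaldehyde | O=Cc1cc(-c2cc(O)c(O)c(O)c2C=O)c(O)c(O)c1O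
F8 | step 6 | 6-bromo-2,3,4-tris(benzyloxy)benzaldehyde | O=Cc1c(Br)cc(OCc2ccccc2)c(OCc2ccccc2)c1OCc1ccccc1
F9 | step 6 | 2,3,4-tris(benzyloxy)-5-(4,4,5,5-tetramethyl-1,3,2-dioxaborolan-2-yl)benzaldehyde | O=Cc1cc(B2OC(C)(C)C(C)(C)O2)c(OCc2ccccc2)c(OCc2ccccc2)c1OCc1ccccc1
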